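A small charge is what you are asked about: the ochre run, with less starting material and less coupling partner than any run so far.

| flask | starting material | coupling partner | time |
|---|---|---|---|
| red | 0.250 M | 0.200 M |  |
| blue | 0.500 M | 0.200 M |  |
| grey | 0.250 M | 0.300 M |  |
| ochre | 0.0800 M | 0.0300 M | 73 min |

| run | time / min | [target] / M |
|---|---|---|
| red run | 9.1 | 0.0548 |
| red run | 18 | 0.0791 |
| red run | 27 | 0.0923 |
| red run | 36 | 0.1003 |
| red run | 46 | 0.1041 |
| red run | 55 | 0.1091 |
| red run | 64 | 0.1095 |
| red run | 73 | 0.1101 |
| blue run | 9.1 | 0.0783 |
| blue run | 18 | 0.1087 |
| blue run | 27 | 0.1247 |
| blue run | 36 | 0.1353 |
| blue run | 46 | 0.1418 |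
| blue run | 55 | 0.1432 |
| blue run | 64 | 0.1461 |
| blue run | 73 | 0.1488 |
| grey run | 9.1 | 0.0795 |
| grey run | 18 | 0.1105 |
| grey run | 27 | 0.1258 |
| grey run | 36 | 0.1312 |
| grey run | 46 | 0.1374 |
| grey run | 55 | 0.1392 |
| grey run | 64 | 0.1406 |
| grey run | 73 | 0.1409 |

(readings scatter by 0.001 M)

* the power of [starting material] that the first rate follows, about the charge of the red run; measure it at two percent of starting material made into target (one fixed amount of target, the same in the runs compared)
* the power of [coupling partner] that the first rate follows, about the charge of the red run; measure it at two percent of starting material made into target
* target in the ochre run at 73 min, as a share of the starting material charged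

- Overall: starting material + coupling partner -> target.
- Constant volume, constant temperature.
- The analysis sees a species whether free or bound.
- "The second partner" is coupling partner.
- An order is taken over about fifteen percent of the charge, up and down.

Read each reading as a share of the coupling partner charged, the smaller charge in ochre.

1. First instants, blue run: at 9.1 min the target already stands at 39.1% of the partner charged. Yet a charge of starting material twice red's gives a first reading 1.43 times red's.

2. Middle, blue run: the mean rate falls from 0.00860 M/min before the first reading to 0.00342 M/min between the first and second, slower.

3. End, blue run: the last interval adds 0.00270 M, with the share at 74.4%.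

4. My reckoning: for ochre, 350 M·s is the dose, the charge of starting material times the time. If every step took two molecules, flasks with one ratio of charges would show equal shares at equal dose. Ochre's ratio of starting material to partner is 2.67, blue's 2.50, red's 1.25 and grey's 0.833, so I scale from blue.

Blue's first two readings stand at doses 273 M·s and 540 M·s, with shares 39.1% and 54.3%. Replacing the curve there by its mean slope gives 43.6% of the partner, which is 16.3% of the starting material.

I take that as a low estimate. The chord runs under blue's bending curve, ochre's ratio is higher, and step 1 shows the first reading growing less steeply than the charge.

5. The forecast says “this is an equilibrium rather than completion”. It gives an order of 0.55 in starting material, an order of 1 in coupling partner, and 13.7% of the starting material for ochre (range 12.5% to 15%), which stands below my estimate.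

6. The ochre run gives 18.1%, above the forecast's range.

    starting material + coupling partner ⇌ intermediate (0.4554 /M/min, 0.09300 /min)
    intermediate → target (2.034 /min)
    2 starting material ⇌ idle substrate dimer, settled at all times (5.410 /M)
    2 starting material → homo dimer (0.6840 /M/min)

The first rate follows starting material to the power 0.53 and coupling partner to the power 0.83. At its dose of 350 M·s, the target in the ochre run equals 48.4% of the partner charged, more than the chord's 43.6%. The blue run comes to a quarter of its starting material charged at 26.4 min, a dose of 791 M·s, 2.26 times ochre's, and there the target equals 62.5% of the partner charged.

The data stem from a simulated flask with constants of no real substance.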